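## Analysis of the target

Compound 35 (C33H38O9) consists of two halves joined at a spiro acylal carbon. The first half is a cage, a 4-oxatricyclo[4.3.1.0(3,7)]dec-8-en-2-one. It is a bicyclo[2.2.2]octenone (bridgeheads C1 and C7; bridges C2–C3, C8=C9 and C10–C6) with a tetrahydrofuran (C3–O4–C5–C6–C7) fused across it. C1 carries a tertiary hydroxyl, C2 is a ketone, C3 carries a prenyl group and the ether oxygen, C5 is the gem-dimethyl carbon and C8 carries a carboxyl carbon. The second half is a 2H-pyran-fused cyclohexenedione derived from a prenylated hydroxyquinone; its former hydroxyl carbon is the spiro centre of a 1,3-dioxin-4-one whose other members are the C8 carboxyl group and the C7 oxygen. Of the six stereocentres, four (C1, C3, C6, C7) are locked to each other by the cage, so only their common absolute sense must be set; the spiro carbon and the neighbouring CH(prenyl) must be related to the cage in the last step. Sensitive groups are the two prenyl groups and the chromene alkene (acid, oxidants), the bridgehead α-ketol C1/C2 (acyloin shift) and the acylal, which loses its carboxylate by β-elimination once the adjacent C–H is enolised. The difficulty lies in four contiguous fully substituted carbons (C1, C2, C3, C7), three of them oxygenated, next to a bridge that has to be closed. The strategy rests on one feature: the carbinol C1 and the bridge methylene C10 are the two carbons of a spiro epoxide on a cyclohexenone, and the methine C6 at the other end of C10 becomes acidic if C5 is temporarily a lactone carbonyl instead of the gem-dimethyl carbon.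

## Retrosynthetic reasoning

**35 to 24 and 32.** The two C–O bonds at the spiro carbon are cut: the acyl–oxygen bond and the bond from the C7 oxygen. This is the most fragile part of the molecule, so it is made last, and the cut divides 35 into cage acid 24 and hydroxyquinone 32. The forward reaction must acylate the vinylogous acid 32 (via 33 to 34), add the C7 hydroxyl to the acyloxy-bearing quinone carbon, and protonate the neighbouring carbon without expelling the carboxylate.

**24 back to 18.** The acid is freed from tert-butyl ester 22, which tolerates every nucleophile used earlier. The O4–C5 bond of 22 comes from cyclodehydration of diol 21, and the two methyl groups on C5 come from double methyl addition to the lactone carbonyl of the cage. A methyl nucleophile cannot be expected to tell the lactone from the C2 ketone, so the ketone is reduced first (18 to 19), the methyl groups are added (20), and the ketone is restored (21) before ring closure. This costs two redox steps, but it removes a chemoselectivity gamble.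

**18 to 16 (key disconnection).** The C6–C10 bond is cut. C10 is an unfunctionalised CH2 next to a tertiary carbinol, which is the retron of an epoxide opened at its CH2. C6 is α to the lactone carbonyl in 18, so it can be the nucleophile. No other bond of the bicycle offers both a nucleophilic and a strained electrophilic partner without added functionality. The cut removes the cage and its strain and leaves the cis-fused bicyclic lactone 16, in which three of the four cage stereocentres are already present. The forward reaction must bring the lactone enolate carbon (dianion 17) onto the epoxide CH2 across the ring.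

**16 to 13 and 14.** The C3–prenyl bond is cut. C3 is the only enolisable position of the ketone in 13, and alkylation of enolate 15 by 14 at a ring-fusion carbon can only give the cis-fused lactone. The prenyl group is introduced after all oxidations.

**13 to 11.** The spiro epoxide of 13 is taken back to the exocyclic alkene of 11 through epoxy alcohol 12. The secondary hydroxyl next to the alkene directs the epoxidation, so the epoxide CH2 lands on the lactone face, which the key step requires. The same hydroxyl is then oxidised to the ketone that the prenylation needs.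

**11 to 7.** The ester carbon is taken off at the vinyl iodide 9 (carbonylation to 10, then esterification to 11). The exocyclic methylene is taken back to the ketone of 7 (via 8). The iodide is used because the carboxyl carbon sits β to that ketone, a position that can be functionalised only while it is still α to the earlier ketone of 3.

**7 to 6 to 3 and 4.** The lactone C–O bond at C3 is cut to the epoxide of 6, and the C6–C7 bond to the ketone of 3 and acetate 4 (via enolate 5). The epoxide of 3 controls the face of the aldol addition and then supplies both the lactone oxygen and the secondary hydroxyl with the required relative configuration.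

**3 to 2 to 1.** Iodination and a desymmetrising epoxidation lead back to the achiral quinone monoketal 1. This single enantioselective step fixes the absolute configuration of the whole cage.

**32 to 25.** The pyran of 32 is cut by a formal [3+3] disconnection to dihydroxyquinone 30 and enal 31. 30 comes from dimethoxyquinone 29, that from arene 28 by oxidative demethylation, and 28 from 26 (made from phenol 25) and 14 by ortho-metalation via 27.

## Alternatives that were turned down

**Alternative 1:** The cage would be cut at C2–C1 and, further back, at C3–C7 and at a temporary C2–C8 bond. A ketene carrying the ether oxygen and the prenyl group on its α-carbon, tethered through O4–C5–C6 to a cyclohexa-1,3-diene that is a silyl enol ether at C7 and at C1, would add across the C7=C8 enol ether in a [2+2] cycloaddition to give cyclobutanone A1. A 1,3-acyl shift of this 2-vinylcyclobutanone would then move C2 from C8 to C1 and release the four-ring strain into the bicyclo[2.2.2]octenone.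
- For it: the tetrahydrofuran with its gem-dimethyl carbon, the C3 quaternary centre and both bridgehead oxygens are present from the start at the right oxidation level. The tether fixes the relative configuration and two rings form in one step. On these points it is stronger than the chosen route, which must convert a lactone into the ether afterwards.
- Against it: the enol ether that must react is a β-silyloxy acrylate, a push–pull alkene of low nucleophilicity. The ketene is fully substituted and must be generated next to a prenyl alkene. The acyl shift of A1 is the weaker half: such shifts are reversible, compete with decarbonylation and with ring opening by the β-silyloxy group, and must here form a bond to a carbon that already bears oxygen. The cyclisation substrate, with one controlling stereocentre at C6, is not short to make.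
- Comparison: the chosen strategy offers a single SN2 event whose geometry is fixed by the ring system and whose driving force (epoxide strain) also delivers the bridgehead hydroxyl.

**Alternative 2:** The bicyclo[2.2.2]octenone is already present and the cut is made at C3: the C3–O4 bond and the bond from C3 to the prenyl CH2. A rhodium carbenoid generated at C3 from a diazo group next to the C2 ketone would be captured by the oxygen of a 1,1-dimethylallyl ether on the C5 carbinol. The five-membered oxonium ylide would undergo a [2,3]-shift that converts the 1,1-dimethylallyl group into the C3 prenyl group and leaves the tetrahydrofuran, giving A2.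
- For it: the bicyclic core could come from a dearomatisation and Diels–Alder sequence in very few steps. The quaternary ether carbon, the tetrahydrofuran and the prenyl group are made together at the correct oxidation level, with C3 fixed by the bicycle. In convergence and in avoiding any lactone-to-ether adjustment it is stronger than the chosen route.
- Against it: the ether oxygen that must attack the carbenoid lies between two fully substituted carbons and is a hindered, poor nucleophile. The di-tertiary allyl ether is itself hard to prepare. Diazo transfer to a CH2 between a ketone and a bridgehead needs prior activation. The carbenoid has other outlets (cyclopropanation of the C8=C9 enoate, C–H insertion, [1,2]-shift).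
- Comparison: the chosen strategy is longer, but each C–O bond at C3 is made by ordinary polar chemistry that can be controlled step by step.

**Alternative 3:** The cut is the C1–C10 bond. A tertiary radical at C1, flanked by the protected oxygen, the C2 ketone and the C8=C9 alkene and formed by homolysis of a C1–Se bond, would add to the terminal carbon of an exocyclic methylene at C6 of a preformed tetrahydrofuran (6-endo closure). Hydrogen transfer to the C6 radical would give A3; because the radical is planar, both epimers of its precursor converge.
- For it: neutral conditions; the gem-dimethyl tetrahydrofuran and the C3 prenyl group are carried through untouched; no strong base meets the β-hydroxy carbonyl array; the same ring is closed as in the chosen key step without a later lactone adjustment. In functional-group economy it is at least as strong.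
- Against it: the radical is stabilised three times (alkoxy, acyl, allyl) and should add slowly and reversibly. Premature reduction and reaction through the other end of the allyl system compete. A tertiary selenide next to a ketone must be made. The bridgehead oxygen arrives protected, so an acetal cleavage is added late.
- Comparison: the chosen route closes the same bicycle by an irreversible polar step, needs neither tin nor selenium, and delivers the C1 hydroxyl free.

Key step: step 11

Remarks on the chemistry (assumptions):
- The pseudoenantiomer of the cinchona salt in step 1 is chosen to favour the (1R,6S)-epoxide.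
- The configuration of 35 at the spiro carbon and at the adjacent CH(prenyl) is taken to be the thermodynamic outcome of reversible ring closure and enolisation.
- The carbinol centres created in 8 and in 19/20 are left undefined because they are destroyed again in steps 5 and 14.

## Route

Step 1
Reactants: 1 4,4-dimethoxycyclohexa-2,5-dien-1-one
Product: 2 (1R,6S)-5,5-dimethoxy-7-oxabicyclo[4.1.0]hept-3-en-2-one
Conditions: t-BuOOH (1.1 equiv), NaOH (aq.), N-benzylcinchoninium or N-benzylcinchonidinium chloride (10 mol %, using the salt that gives the (1R,6S)-epoxide), toluene, 0 °C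
Reagents that add atoms: tert-butyl hydroperoxide, CC(C)(C)OO
Why: Weitz–Scheffer nucleophilic epoxidation under chiral phase-transfer catalysis; the cinchona ammonium peroxide ion pair should distinguish the two enantiotopic faces of each enone alkene of the planar dienone, and limiting the peroxide holds the reaction at the mono-epoxide.

Step 2
Reactants: 2 (1R,6S)-5,5-dimethoxy-7-oxabicyclo[4.1.0]hept-3-en-2-one
Product: 3 (1R,6S)-3-iodo-5,5-dimethoxy-7-oxabicyclo[4.1.0]hept-3-en-2-one
Conditions: I2, pyridine, CH2Cl2, 0 °C → rt
Reagents that add atoms: iodine, II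
Why: α-Iodination of an enone by conjugate addition of pyridine, iodination of the enolate and elimination (Baylis–Hillman-type mechanism); only the remaining enone alkene can react and the epoxide centres are untouched.

Step 3
Reactants: 3 (1R,6S)-3-iodo-5,5-dimethoxy-7-oxabicyclo[4.1.0]hept-3-en-2-one; 4 tert-butyl acetate
Product: 6 tert-butyl 2-[2-hydroxy-3-iodo-5,5-dimethoxy-7-oxabicyclo[4.1.0]hept-3-en-2-yl]acetate (hydroxyl cis to the epoxide oxygen), via lithium enolate of tert-butyl acetate 5 (not isolated)
Conditions: LiN(iPr)2, 4, THF, −78 °C; then 3, −78 °C; AcOH quench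
Reagents that add atoms: none
Why: Aldol-type 1,2-addition of an ester enolate to the ketone; as with other nucleophiles and 2,3-epoxycyclohexanones the enolate should approach anti to the epoxide oxygen, so the acetate arm is trans and the new hydroxyl cis to the epoxide. A cold quench prevents retro-aldol.

Step 4
Reactants: 6 tert-butyl 2-[2-hydroxy-3-iodo-5,5-dimethoxy-7-oxabicyclo[4.1.0]hept-3-en-2-yl]acetate
Product: 7 cis-fused 3a,7-dihydroxy-4-iodo-3,3a,7,7a-tetrahydro-1-benzofuran-2,6-dione (7-OH cis to 3a-OH and trans to the lactone oxygen)
Conditions: CF3CO2H, CH2Cl2, 0 °C; then H2O, 0 °C → rt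
Reagents that add atoms: water, O
Why: Acid-promoted lactonisation by 5-exo opening of the epoxide: the ester carbonyl attacks the epoxide carbon next to the carbinol from the face opposite the epoxide oxygen (inversion) and loses 2-methylpropene, giving the cis-fused β-hydroxy γ-lactone; the epoxide carbon next to the electron-poor ketal is not attacked. Water then hydrolyses the dimethyl ketal to the enone.

Step 5
Reactants: 7 cis-fused 3a,7-dihydroxy-4-iodo-3,3a,7,7a-tetrahydro-1-benzofuran-2,6-dione
Product: 9 3a,7-dihydroxy-4-iodo-6-methylidene-3a,6,7,7a-tetrahydro-1-benzofuran-2(3H)-one (configuration as in 7), via β-hydroxysilane adduct 8 (not isolated)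
Conditions: Me3SiCH2Li, CeCl3, THF, −78 °C; then HF (aq.), MeCN, 0 °C
Reagents that add atoms: (trimethylsilyl)methyllithium, [Li]C[Si](C)(C)C
Why: Peterson methylenation; the weakly basic organocerium reagent should add 1,2 to the ketone without enolising next to the β-acyloxy group and without attacking the lactone at −78 °C, and acid eliminates the β-hydroxysilane to the exocyclic alkene. No reducing metal is present that could remove the vinylic iodine.

Step 6
Reactants: 9 3a,7-dihydroxy-4-iodo-6-methylidene-3a,6,7,7a-tetrahydro-1-benzofuran-2(3H)-one
Product: 10 3a,7-dihydroxy-6-methylidene-2-oxo-2,3,3a,6,7,7a-hexahydro-1-benzofuran-4-carboxylic acid (configuration as in 7)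
Conditions: Pd(OAc)2 (5 mol %), PPh3, CO (1 atm), KOAc, DMF/H2O, 50 °C
Reagents that add atoms: carbon monoxide, [C-]#[O+]; water, O
Why: Palladium-catalysed hydroxycarbonylation of a dienyl iodide (oxidative addition to zerovalent palladium, CO insertion, hydrolysis of the acylpalladium); the mild acetate base should leave the lactone and the allylic alcohol alone.

Step 7
Reactants: 10 3a,7-dihydroxy-6-methylidene-2-oxo-2,3,3a,6,7,7a-hexahydro-1-benzofuran-4-carboxylic acid
Product: 11 tert-butyl 3a,7-dihydroxy-6-methylidene-2-oxo-2,3,3a,6,7,7a-hexahydro-1-benzofuran-4-carboxylate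
Conditions: O-tert-butyl-N,N'-diisopropylisourea, CH2Cl2, rt
Reagents that add atoms: O-tert-butyl-N,N'-diisopropylisourea, CC(C)N=C(OC(C)(C)C)NC(C)C
Why: Esterification by O-alkylisourea alkylation; only the carboxylic acid is acidic enough to protonate the isourea, so both hydroxyls stay free.

Step 8
Reactants: 11 tert-butyl 3a,7-dihydroxy-6-methylidene-2-oxo-2,3,3a,6,7,7a-hexahydro-1-benzofuran-4-carboxylate
Product: 12 tert-butyl 3a,7-dihydroxy-2-oxo-3,3a,7,7a-tetrahydro-2H-spiro[1-benzofuran-6,2'-oxirane]-4-carboxylate (oxirane oxygen cis to the 7-OH; oxirane CH2 on the lactone face)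
Conditions: VO(acac)2 (5 mol %), t-BuOOH, CH2Cl2, 0 °C → rt
Reagents that add atoms: tert-butyl hydroperoxide, CC(C)(C)OO
Why: Hydroxyl-directed epoxidation: the vanadium peroxide bound to the allylic secondary alkoxide delivers oxygen to the exocyclic methylene on the face of that hydroxyl, which places the epoxide CH2 on the lactone face. The ester-conjugated ring alkene is too electron-poor to react.

Step 9
Reactants: 12 tert-butyl 3a,7-dihydroxy-2-oxo-3,3a,7,7a-tetrahydro-2H-spiro[1-benzofuran-6,2'-oxirane]-4-carboxylate
Product: 13 tert-butyl 3a-hydroxy-2,7-dioxo-3,3a,7,7a-tetrahydro-2H-spiro[1-benzofuran-6,2'-oxirane]-4-carboxylate (oxirane CH2 on the lactone face)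
Conditions: Dess–Martin periodinane, NaHCO3, CH2Cl2, rt
Reagents that add atoms: none
Why: Dess–Martin oxidation of the only secondary alcohol under buffered neutral conditions that should spare the epoxide and avoid dehydration of the β-hydroxy ketone.

Step 10
Reactants: 13 tert-butyl 3a-hydroxy-2,7-dioxo-3,3a,7,7a-tetrahydro-2H-spiro[1-benzofuran-6,2'-oxirane]-4-carboxylate; 14 1-bromo-3-methylbut-2-ene
Product: 16 tert-butyl 3a-hydroxy-7a-(3-methylbut-2-en-1-yl)-2,7-dioxo-3,3a,7,7a-tetrahydro-2H-spiro[1-benzofuran-6,2'-oxirane]-4-carboxylate (cis-fused; prenyl cis to the 3a-OH; oxirane CH2 on the lactone face), via dilithium alkoxide ketone enolate 15 (not isolated)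
Conditions: LiN(SiMe3)2 (2.1 equiv), THF, −78 °C; then 14, DMPU, −78 → −40 °C; AcOH quench
Reagents that add atoms: none
Why: C-Alkylation of a ketone enolate; after the hydroxyl, the base removes the single α-hydrogen of the ketone (more acidic than the lactone α-hydrogens), and the alkoxide in the dianion cannot be eliminated. Prenyl bromide can only enter on the face that keeps the γ-lactone cis-fused, so the prenyl group replaces hydrogen with retention.

Step 11
Reactants: 16 tert-butyl 3a-hydroxy-7a-(3-methylbut-2-en-1-yl)-2,7-dioxo-3,3a,7,7a-tetrahydro-2H-spiro[1-benzofuran-6,2'-oxirane]-4-carboxylate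
Product: 18 tert-butyl 1,7-dihydroxy-3-(3-methylbut-2-en-1-yl)-2,5-dioxo-4-oxatricyclo[4.3.1.0(3,7)]dec-8-ene-8-carboxylate (caged lactone; configuration as in the compound list), via dilithium alkoxide lactone enolate 17 (not isolated)
Conditions: LiN(SiMe3)2 (2.2 equiv), THF, −78 °C → 0 °C; AcOH quench at −78 °C
Reagents that add atoms: none
Why: Two equivalents of amide base remove first the tertiary O–H and then a lactone α-hydrogen, the only acidic C–H left because the ketone lies between two fully substituted carbons; in dianion 17 the enolate carbon C6 attacks the unsubstituted epoxide carbon C10 anti to its C–O bond, which forms the C6–C10 bond, closes the bicyclo[2.2.2]octenone and leaves the epoxide oxygen as the bridgehead alkoxide at C1. The closest known reaction type is the intramolecular alkylation of an ester enolate (β-hydroxy ester dianion) by an epoxide. The new six-membered ring (C6, C10, C1, C9, C8, C7) closes by SN2 attack with the breaking C–O bond exocyclic to the forming ring (6-exo-tet in the bond-based sense, both epoxide carbons becoming ring members), through a boat conformer of the cyclohexenone in which C10 and C6 are the flagpole substituents and O–C10···C6 are nearly collinear. The one new stereocentre, C6, is fixed by the cis-fused lactone and the cage, since C6 can reach C10 only on the face that leaves its carbonyl substituent directed toward C3. Attack at the primary and not the quaternary epoxide carbon is secured by sterics and by the strained bicyclo[2.2.1] skeleton the other mode would need. The epoxide CH2 lies on the lactone face because of step 8, and the C7 alkoxide lies on the opposite face and cannot reach it. Working through the dianion blocks retro-aldol cleavage and β-elimination of the C7 oxygen, and epoxide strain drives a bridging alkylation that would otherwise be slow.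

Step 12
Reactants: 18 tert-butyl 1,7-dihydroxy-3-(3-methylbut-2-en-1-yl)-2,5-dioxo-4-oxatricyclo[4.3.1.0(3,7)]dec-8-ene-8-carboxylate
Product: 19 tert-butyl 1,2,7-trihydroxy-3-(3-methylbut-2-en-1-yl)-5-oxo-4-oxatricyclo[4.3.1.0(3,7)]dec-8-ene-8-carboxylate (either epimer at C2)
Conditions: NaBH4, CeCl3·7H2O, MeOH, −40 °C
Reagents that add atoms: none
Why: Luche reduction of the ketone, which would otherwise compete with the lactone for the methyl nucleophile of step 13; the lactone and the hindered tert-butyl enoate should not be reduced at this temperature.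

Step 13
Reactants: 19 tert-butyl 1,2,7-trihydroxy-3-(3-methylbut-2-en-1-yl)-5-oxo-4-oxatricyclo[4.3.1.0(3,7)]dec-8-ene-8-carboxylate
Product: 20 tert-butyl 1,4,5,6-tetrahydroxy-7-(2-hydroxypropan-2-yl)-6-(3-methylbut-2-en-1-yl)bicyclo[2.2.2]oct-2-ene-2-carboxylate (6-OH and the C7 side chain syn to each other)
Conditions: MeLi (excess), CeCl3, THF, −78 → 0 °C
Reagents that add atoms: methyllithium, [Li]C
Why: Double 1,2-addition of methylcerium to the lactone carbonyl gives the tertiary carbinol and frees the C3 oxygen of the cage; the organocerium reagent is nucleophilic but weakly basic, so the intermediate methyl ketone is not enolised and retro-aldol is not triggered. The hindered tert-butyl enoate should not undergo 1,2- or conjugate addition.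

Step 14
Reactants: 20 tert-butyl 1,4,5,6-tetrahydroxy-7-(2-hydroxypropan-2-yl)-6-(3-methylbut-2-en-1-yl)bicyclo[2.2.2]oct-2-ene-2-carboxylate
Product: 21 tert-butyl 1,4,6-trihydroxy-7-(2-hydroxypropan-2-yl)-6-(3-methylbut-2-en-1-yl)-5-oxobicyclo[2.2.2]oct-2-ene-2-carboxylate
Conditions: IBX, DMSO, rt
Reagents that add atoms: none
Why: IBX oxidation of the only secondary alcohol; IBX converts alcohols flanked by tertiary hydroxyls into α-ketols without glycol cleavage.

Step 15
Reactants: 21 tert-butyl 1,4,6-trihydroxy-7-(2-hydroxypropan-2-yl)-6-(3-methylbut-2-en-1-yl)-5-oxobicyclo[2.2.2]oct-2-ene-2-carboxylate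
Product: 22 tert-butyl 1,7-dihydroxy-5,5-dimethyl-3-(3-methylbut-2-en-1-yl)-2-oxo-4-oxatricyclo[4.3.1.0(3,7)]dec-8-ene-8-carboxylate
Conditions: camphor-10-sulfonic acid (10 mol %), 4 Å molecular sieves, CH2Cl2, rt
Reagents that add atoms: none
Why: Acid-catalysed cyclodehydration of a 1,4-diol (SN1): the acyclic tertiary carbinol ionises and is captured by the C3 hydroxyl, which the bicycle holds next to it, closing the tetrahydrofuran. The other hydroxyls could only form a four-membered ring or are out of reach, and catalytic sulfonic acid at room temperature should spare the tert-butyl ester.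

Step 16
Reactants: 22 tert-butyl 1,7-dihydroxy-5,5-dimethyl-3-(3-methylbut-2-en-1-yl)-2-oxo-4-oxatricyclo[4.3.1.0(3,7)]dec-8-ene-8-carboxylate
Product: 24 1,7-dihydroxy-5,5-dimethyl-3-(3-methylbut-2-en-1-yl)-2-oxo-4-oxatricyclo[4.3.1.0(3,7)]dec-8-ene-8-carboxylic acid, via tris(trimethylsilyl) derivative 23 (not isolated)
Conditions: Me3SiOTf, 2,6-lutidine, CH2Cl2, 0 °C; then citric acid, MeOH/H2O, rt
Reagents that add atoms: none
Why: Silyl triflate cleavage of a tert-butyl ester (O-silylation, loss of 2-methylpropene) under buffered aprotic conditions that should leave the prenyl group alone; the silyl ester and the two silyl ethers formed alongside are solvolysed in the second stage.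

Step 17
Reactants: 25 3,4,5-trimethoxyphenol
Product: 26 1,2,3,5-tetramethoxybenzene
Conditions: MeI, K2CO3, acetone, reflux
Reagents that add atoms: iodomethane, CI
Why: Williamson ether synthesis on the phenoxide.

Step 18
Reactants: 26 1,2,3,5-tetramethoxybenzene; 14 1-bromo-3-methylbut-2-ene
Product: 28 1,2,3,5-tetramethoxy-4-(3-methylbut-2-en-1-yl)benzene, via (2,3,4,6-tetramethoxyphenyl)lithium 27 (not isolated)
Conditions: n-BuLi, TMEDA, THF, 0 °C; then CuBr·SMe2 (10 mol %), 14, −78 °C → rt
Reagents that add atoms: none
Why: Directed ortho-metalation between two methoxy groups (the two free ring positions are equivalent by symmetry), then copper-catalysed SN2 allylation at the primary carbon of the bromide, which gives the linear prenyl group.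

Step 19
Reactants: 28 1,2,3,5-tetramethoxy-4-(3-methylbut-2-en-1-yl)benzene
Product: 29 2,6-dimethoxy-3-(3-methylbut-2-en-1-yl)cyclohexa-2,5-diene-1,4-dione
Conditions: (NH4)2Ce(NO3)6, MeCN/H2O, 0 °C
Reagents that add atoms: water, O
Why: Oxidative demethylation by tetravalent cerium at the only para-dimethoxy pair gives the p-quinone; a short reaction at 0 °C should spare the prenyl alkene.

Step 20
Reactants: 29 2,6-dimethoxy-3-(3-methylbut-2-en-1-yl)cyclohexa-2,5-diene-1,4-dione
Product: 30 2,6-dihydroxy-3-(3-methylbut-2-en-1-yl)cyclohexa-2,5-diene-1,4-dione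
Conditions: NaOH (aq.), THF, 0 °C → rt; then HCl (aq.), 0 °C
Reagents that add atoms: sodium hydroxide, [Na+].[OH-]
Why: Hydrolysis of the two vinylogous esters by addition–elimination of hydroxide at the methoxy-bearing quinone carbons; cold, brief acidification avoids acid-induced cyclisation of the prenyl group.

Step 21
Reactants: 30 2,6-dihydroxy-3-(3-methylbut-2-en-1-yl)cyclohexa-2,5-diene-1,4-dione; 31 3-methylbut-2-enal
Product: 32 7-hydroxy-2,2-dimethyl-6-(3-methylbut-2-en-1-yl)-2H-chromene-5,8-dione
Conditions: ethylenediammonium diacetate (20 mol %), toluene, 80 °C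
Reagents that add atoms: none
Why: Knoevenagel condensation at the only unsubstituted nucleophilic ring carbon followed by oxa-6π electrocyclisation (formal [3+3] chromene annulation); closure through the neighbouring hydroxyl oxygen keeps the para-quinone, as with other 2-hydroxy-1,4-quinones.

Step 22
Reactants: 24 1,7-dihydroxy-5,5-dimethyl-3-(3-methylbut-2-en-1-yl)-2-oxo-4-oxatricyclo[4.3.1.0(3,7)]dec-8-ene-8-carboxylic acid; 32 7-hydroxy-2,2-dimethyl-6-(3-methylbut-2-en-1-yl)-2H-chromene-5,8-dione
Product: 35 CNP0222516.1 (configuration as in the compound list), via mixed 2,4,6-trichlorobenzoic anhydride 33 (not isolated), via acyloxyquinone ester 34 (not isolated)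
Conditions: 2,4,6-trichlorobenzoyl chloride, Et3N, THF, 0 °C; then 32, DMAP (cat.), toluene, 0 °C → rt; then pyridinium p-toluenesulfonate, CH2Cl2, rt
Reagents that add atoms: none
Why: Yamaguchi esterification acylates the vinylogous acid; under buffered, mildly acidic conditions the cage C7 hydroxyl should then add to the acyloxy-bearing quinone carbon (intramolecular oxa-Michael addition, 6-exo-trig) and the enol ketonise to the CH(prenyl) centre. Ring closure and enolisation are reversible, so both new stereocentres are expected to settle under thermodynamic control; base is avoided here because an enolate next to the acylal would expel the carboxylate.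

## Compound list

1 | 4,4-dimethoxycyclohexa-2,5-dien-1-one | COC1(OC)C=CC(=O)C=C1 | starting material
2 | (1R,6S)-5,5-dimethoxy-7-oxabicyclo[4.1.0]hept-3-en-2-one | O=C1C=CC(OC)(OC)[C@H]2O[C@@H]12 | intermediate
3 | (1R,6S)-3-iodo-5,5-dimethoxy-7-oxabicyclo[4.1.0]hept-3-en-2-one | O=C1C(I)=CC(OC)(OC)[C@H]2O[C@@H]12 | intermediate
4 | tert-butyl acetate | CC(=O)OC(C)(C)C | starting material
5 | lithium enolate of tert-butyl acetate | [Li+].[O-]C(=C)OC(C)(C)C | intermediate (not isolated)
6 | tert-butyl 2-[2-hydroxy-3-iodo-5,5-dimethoxy-7-oxabicyclo[4.1.0]hept-3-en-2-yl]acetate, hydroxyl cis to the epoxide oxygen | CC(C)(C)OC(=O)C[C@]1(O)C(I)=CC(OC)(OC)[C@H]2O[C@@H]12 | intermediate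
7 | cis-fused 3a,7-dihydroxy-4-iodo-3,3a,7,7a-tetrahydro-1-benzofuran-2,6-dione, 7-OH cis to 3a-OH | O=C1C[C@]2(O)C(I)=CC(=O)[C@@H](O)[C@@H]2O1 | intermediate
8 | 3a,6,7-trihydroxy-4-iodo-6-[(trimethylsilyl)methyl]-3a,6,7,7a-tetrahydro-1-benzofuran-2(3H)-one, C6 undefined | O=C1C[C@]2(O)C(I)=CC(O)(C[Si](C)(C)C)[C@@H](O)[C@@H]2O1 | intermediate (not isolated)
9 | 3a,7-dihydroxy-4-iodo-6-methylidene-3a,6,7,7a-tetrahydro-1-benzofuran-2(3H)-one | O=C1C[C@]2(O)C(I)=CC(=C)[C@@H](O)[C@@H]2O1 | intermediate
10 | 3a,7-dihydroxy-6-methylidene-2-oxo-2,3,3a,6,7,7a-hexahydro-1-benzofuran-4-carboxylic acid | O=C1C[C@]2(O)C(C(=O)O)=CC(=C)[C@@H](O)[C@@H]2O1 | intermediate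
11 | tert-butyl 3a,7-dihydroxy-6-methylidene-2-oxo-2,3,3a,6,7,7a-hexahydro-1-benzofuran-4-carboxylate | O=C1C[C@]2(O)C(C(=O)OC(C)(C)C)=CC(=C)[C@@H](O)[C@@H]2O1 | intermediate
12 | tert-butyl 3a,7-dihydroxy-2-oxo-3,3a,7,7a-tetrahydro-2H-spiro[1-benzofuran-6,2'-oxirane]-4-carboxylate, oxirane oxygen cis to 7-OH | O=C1C[C@]2(O)C(C(=O)OC(C)(C)C)=C[C@]3(CO3)[C@@H](O)[C@@H]2O1 | intermediate
13 | tert-butyl 3a-hydroxy-2,7-dioxo-3,3a,7,7a-tetrahydro-2H-spiro[1-benzofuran-6,2'-oxirane]-4-carboxylate | O=C1C[C@]2(O)C(C(=O)OC(C)(C)C)=C[C@]3(CO3)C(=O)[C@@H]2O1 | intermediate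
14 | 1-bromo-3-methylbut-2-ene (prenyl bromide) | CC(C)=CCBr | starting material
15 | dilithium alkoxide ketone enolate of 13 | [Li+].[Li+].O=C1C[C@]2([O-])C(C(=O)OC(C)(C)C)=C[C@]3(CO3)C([O-])=C2O1 | intermediate (not isolated)
16 | tert-butyl 3a-hydroxy-7a-(3-methylbut-2-en-1-yl)-2,7-dioxo-3,3a,7,7a-tetrahydro-2H-spiro[1-benzofuran-6,2'-oxirane]-4-carboxylate (key-step precursor) | CC(C)(C)OC(=O)C1=C[C@]2(CO2)C(=O)[C@]3(CC=C(C)C)OC(=O)C[C@]13O | intermediate
17 | dilithium alkoxide lactone enolate of 16 | [Li+].[Li+].CC(C)(C)OC(=O)C1=C[C@]2(CO2)C(=O)[C@]3(CC=C(C)C)OC([O-])=C[C@]13[O-] | intermediate (not isolated)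
18 | tert-butyl 1,7-dihydroxy-3-(3-methylbut-2-en-1-yl)-2,5-dioxo-4-oxatricyclo[4.3.1.0(3,7)]dec-8-ene-8-carboxylate (key-step product) | CC(C)(C)OC(=O)C1=C[C@]3(O)C[C@H]4C(=O)O[C@@](CC=C(C)C)(C3=O)[C@@]14O | intermediate
19 | tert-butyl 1,2,7-trihydroxy-3-(3-methylbut-2-en-1-yl)-5-oxo-4-oxatricyclo[4.3.1.0(3,7)]dec-8-ene-8-carboxylate, either epimer at C2 | CC(C)(C)OC(=O)C1=C[C@]3(O)C[C@H]4C(=O)O[C@@](CC=C(C)C)(C3O)[C@@]14O | intermediate
20 | tert-butyl 1,4,5,6-tetrahydroxy-7-(2-hydroxypropan-2-yl)-6-(3-methylbut-2-en-1-yl)bicyclo[2.2.2]oct-2-ene-2-carboxylate, either epimer at C5 | CC(C)(C)OC(=O)C1=C[C@]3(O)C[C@@H](C(C)(C)O)[C@@]1(O)[C@](O)(CC=C(C)C)C3O | intermediate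
21 | tert-butyl 1,4,6-trihydroxy-7-(2-hydroxypropan-2-yl)-6-(3-methylbut-2-en-1-yl)-5-oxobicyclo[2.2.2]oct-2-ene-2-carboxylate | CC(C)(C)OC(=O)C1=C[C@]3(O)C[C@@H](C(C)(C)O)[C@@]1(O)[C@](O)(CC=C(C)C)C3=O | intermediate
22 | tert-butyl 1,7-dihydroxy-5,5-dimethyl-3-(3-methylbut-2-en-1-yl)-2-oxo-4-oxatricyclo[4.3.1.0(3,7)]dec-8-ene-8-carboxylate | CC(C)(C)OC(=O)C1=C[C@]3(O)C[C@H]4C(C)(C)O[C@@](CC=C(C)C)(C3=O)[C@@]14O | intermediate
23 | trimethylsilyl 5,5-dimethyl-3-(3-methylbut-2-en-1-yl)-2-oxo-1,7-bis(trimethylsilyloxy)-4-oxatricyclo[4.3.1.0(3,7)]dec-8-ene-8-carboxylate | C[Si](C)(C)OC(=O)C1=C[C@]3(O[Si](C)(C)C)C[C@H]4C(C)(C)O[C@@](CC=C(C)C)(C3=O)[C@@]14O[Si](C)(C)C | intermediate (not isolated)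
24 | 1,7-dihydroxy-5,5-dimethyl-3-(3-methylbut-2-en-1-yl)-2-oxo-4-oxatricyclo[4.3.1.0(3,7)]dec-8-ene-8-carboxylic acid | OC(=O)C1=C[C@]3(O)C[C@H]4C(C)(C)O[C@@](CC=C(C)C)(C3=O)[C@@]14O | intermediate
25 | 3,4,5-trimethoxyphenol | COc1cc(O)cc(OC)c1OC | starting material
26 | 1,2,3,5-tetramethoxybenzene | COc1cc(OC)cc(OC)c1OC | intermediate
27 | (2,3,4,6-tetramethoxyphenyl)lithium | [Li]c1c(OC)cc(OC)c(OC)c1OC | intermediate (not isolated)
28 | 1,2,3,5-tetramethoxy-4-(3-methylbut-2-en-1-yl)benzene | COc1cc(OC)c(CC=C(C)C)c(OC)c1OC | intermediate
29 | 2,6-dimethoxy-3-(3-methylbut-2-en-1-yl)cyclohexa-2,5-diene-1,4-dione | COC1=CC(=O)C(CC=C(C)C)=C(OC)C1=O | intermediate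
30 | 2,6-dihydroxy-3-(3-methylbut-2-en-1-yl)cyclohexa-2,5-diene-1,4-dione | CC(C)=CCC1=C(O)C(=O)C(O)=CC1=O | intermediate
31 | 3-methylbut-2-enal | CC(C)=CC=O | starting material
32 | 7-hydroxy-2,2-dimethyl-6-(3-methylbut-2-en-1-yl)-2H-chromene-5,8-dione | CC(C)=CCC1=C(O)C(=O)C2=C(C=CC(C)(C)O2)C1=O | intermediate
33 | mixed anhydride of 24 and 2,4,6-trichlorobenzoic acid | O=C(OC(=O)C1=C[C@]3(O)C[C@H]4C(C)(C)O[C@@](CC=C(C)C)(C3=O)[C@@]14O)c1c(Cl)cc(Cl)cc1Cl | intermediate (not isolated)
34 | 2,2-dimethyl-6-(3-methylbut-2-en-1-yl)-5,8-dioxo-5,8-dihydro-2H-chromen-7-yl ester of 24 | CC(C)=CCC1=C(OC(=O)C2=C[C@]3(O)C[C@H]4C(C)(C)O[C@@](CC=C(C)C)(C3=O)[C@@]24O)C(=O)C5=C(C=CC(C)(C)O5)C1=O | intermediate (not isolated)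
35 | CNP0222516.1 | CC(C)=CC[C@H]1C(=O)C2=C(OC(C)(C)C=C2)C(=O)[C@@]12OC(=O)C1=C[C@]3(O)C[C@H]4C(C)(C)O[C@@](CC=C(C)C)(C3=O)[C@@]14O2 | target

## Step count and least certain steps

Total: 22 steps (16 on the cage line, 5 on the quinone line, 1 union). Longest linear sequence: 17 steps (steps 1–16 and 22).

**Step 11 (key step).** The most likely failure is a slow closure: lithium lactone enolates are sluggish toward epoxides and a boat conformer is required. If warming is needed, the product dialkoxide may undergo retro-aldol opening at C6–C7 or an acyloin shift of the new α-ketol alkoxide. The fallback sets out from 16 and changes the activation from anionic to Lewis acidic. LiN(SiMe3)2 with Me3SiCl present at −78 °C should trap the dianion as the silyl ketene acetal silyl ether F1. BF3·OEt2 at −78 °C then activates the epoxide for a Mukaiyama-type opening by the ketene acetal carbon, and aqueous HF work-up removes the silyl groups. The route is rejoined at 18.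

**Step 22.** The most likely failure is loss of the carboxylate from the adduct by β-elimination, so that a net substitution replaces the addition. A second risk is poor control at the spiro carbon and the neighbouring C–H if the natural isomer is not the thermodynamic one. The fallback sets out from 34, prepared as in step 22 but kept from acid. Me3SiOTf and 2,6-lutidine at −78 °C should promote a silyl-transfer conjugate addition of the C7 hydroxyl and hold the adduct as the silyl enol ether F2, in which no enolate is present to expel the carboxylate. Buffered HF·pyridine at low temperature then protonates the enol ether at carbon and frees the C1 hydroxyl. The route is rejoined at 35.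

**Step 15.** The most likely failure is protonation of the prenyl alkene, followed by addition of a neighbouring hydroxyl, competing with ionisation of the tertiary carbinol; elimination is a lesser risk. The fallback sets out from 19 and never opens the five-membered ring. One methyl transfer (MeLi/CeCl3 in limited excess, −78 °C) should stop at the methyl lactol F3. Me3Al in CH2Cl2 then replaces the hemiketal hydroxyl by methyl through the cyclic oxocarbenium ion to give the gem-dimethyl ether alcohol F4. IBX oxidation of its secondary alcohol rejoins the route at 22.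

**Step 1.** The most likely failure is insufficient enantioselection on the unsubstituted monoketal, together with over-epoxidation. The fallback sets out from 1 and replaces catalysis by resolution. H2O2/NaOH gives the racemic epoxy enone F5, and Luche reduction gives the racemic cis-epoxy alcohol F6. Lipase-catalysed acylation with vinyl acetate (enzyme chosen so that the unwanted antipode is acylated to acetate F8) leaves the alcohol F7. MnO2 oxidation of F7 rejoins the route at 2.

## Further compounds

F1 | step 11 | tert-butyl 7a-(3-methylbut-2-en-1-yl)-7-oxo-2,3a-bis(trimethylsilyloxy)-3a,7a-dihydro-7H-spiro[1-benzofuran-6,2'-oxirane]-4-carboxylate (silyl ketene acetal silyl ether of 16) | CC(C)(C)OC(=O)C1=C[C@]2(CO2)C(=O)[C@]3(CC=C(C)C)OC(O[Si](C)(C)C)=C[C@]13O[Si](C)(C)C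
F2 | step 22 | trimethylsilyl enol ether of 35 at the CH(prenyl)–C=O unit, with the C1 hydroxyl also silylated | CC(C)=CCC1=C(O[Si](C)(C)C)C2=C(OC(C)(C)C=C2)C(=O)[C@@]13OC(=O)C1=C[C@]4(O[Si](C)(C)C)C[C@H]5C(C)(C)O[C@@](CC=C(C)C)(C4=O)[C@@]15O3
F3 | step 15 | tert-butyl 1,2,5,7-tetrahydroxy-5-methyl-3-(3-methylbut-2-en-1-yl)-4-oxatricyclo[4.3.1.0(3,7)]dec-8-ene-8-carboxylate (methyl lactol; C2 and C5 undefined) | CC(C)(C)OC(=O)C1=C[C@]3(O)C[C@H]4C(C)(O)O[C@@](CC=C(C)C)(C3O)[C@@]14O
F4 | step 15 | tert-butyl 1,2,7-trihydroxy-5,5-dimethyl-3-(3-methylbut-2-en-1-yl)-4-oxatricyclo[4.3.1.0(3,7)]dec-8-ene-8-carboxylate (C2 undefined) | CC(C)(C)OC(=O)C1=C[C@]3(O)C[C@H]4C(C)(C)O[C@@](CC=C(C)C)(C3O)[C@@]14O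
F5 | step 1 | racemic 5,5-dimethoxy-7-oxabicyclo[4.1.0]hept-3-en-2-one | O=C1C=CC(OC)(OC)C2OC12
F6 | step 1 | racemic 5,5-dimethoxy-7-oxabicyclo[4.1.0]hept-3-en-2-ol, hydroxyl cis to the epoxide | OC1C=CC(OC)(OC)C2OC12
F7 | step 1 | 5,5-dimethoxy-7-oxabicyclo[4.1.0]hept-3-en-2-ol, enantiomer with the ring configuration of 2, hydroxyl cis to the epoxide | O[C@H]1C=CC(OC)(OC)[C@H]2O[C@@H]12
F8 | step 1 | acetate of the antipode of F7 | CC(=O)O[C@@H]1C=CC(OC)(OC)[C@@H]2O[C@H]12
A1 | alternative 1 | tetrahydrofuran-fused 2-vinylcyclobutanone, bis(tert-butyldimethylsilyl) ether, methyl ester | COC(=O)[C@@]12C=C(O[Si](C)(C)C(C)(C)C)C[C@H]3C(C)(C)O[C@@](CC=C(C)C)(C1=O)[C@@]23O[Si](C)(C)C(C)(C)C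
A2 | alternative 2 | bis(triethylsilyl) ether of the caged methyl ester | COC(=O)C1=C[C@]3(O[Si](CC)(CC)CC)C[C@H]4C(C)(C)O[C@@](CC=C(C)C)(C3=O)[C@@]14O[Si](CC)(CC)CC
A3 | alternative 3 | caged methyl ester with methoxymethyl-protected C1 carbinol | COC(=O)C1=C[C@]3(OCOC)C[C@H]4C(C)(C)O[C@@](CC=C(C)C)(C3=O)[C@@]14O
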